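The route rests on disconnecting the O1–C2 bond of the pyranone ring C. The feature exploited is the β-aryloxy ketone array O1–C2–C3–C4(=O). C2, the only stereocentre, lies β to the C4 ketone, O1 is the ring A phenol oxygen ortho to that ketone, and C3 is a plain CH2 that can carry a traceless ester. The precursor is therefore an open 2'-hydroxychalcone bearing a tert-butyl ester at C3, assembled by Knoevenagel union of a ring A β-keto ester and a ring B aldehyde. In one flask a chiral bifunctional thiourea closes ring C by oxa-Michael addition and sets C2, then acid strips the ester, CO2 and the O7 protecting group.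

Key step: step 5

Assumption: the route is written for the thiourea pseudo-enantiomer that leads to 2S; a test run shows whether this is the quinine- or the quinidine-derived catalyst (both are commercial).

Step 1
Reactants: 1 3,5-dibromo-4-methoxybenzaldehyde; 2 tributyl(3-methylbut-2-en-1-yl)stannane (2.4 equiv)
Product: 3 4-methoxy-3,5-bis(3-methylbut-2-en-1-yl)benzaldehyde
Conditions: Pd(PPh3)4 (10 mol %), DMF, 100 °C
Reagents that add atoms: none
Why: Double Stille cross-coupling, in which zerovalent palladium inserts into both C–Br bonds of the electron-poor ring, the prenyl group is delivered through its unsubstituted CH2 terminus because bond formation at the tertiary allyl terminus is sterically disfavoured, and the aldehyde is inert to the allylstannane without a Lewis acid.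

Step 2
Reactants: 4 methyl 2,4-dihydroxybenzoate
Product: 5 methyl 2-hydroxy-4-(methoxymethoxy)benzoate
Conditions: MOMCl (1.1 equiv), K2CO3, acetone, 0 °C to rt
Reagents that add atoms: chloromethyl methyl ether (MOMCl), COCCl
Why: Williamson-type O-alkylation that is selective for the 4-OH, because the 2-OH is held in a hydrogen bond to the ester carbonyl and is both less acidic and less nucleophilic.

Step 3
Reactants: 5 methyl 2-hydroxy-4-(methoxymethoxy)benzoate; 6 tert-butyl acetate (4 equiv)
Product: 8 tert-butyl 3-[2-hydroxy-4-(methoxymethoxy)phenyl]-3-oxopropanoate, via lithium enolate of tert-butyl acetate 7 (not isolated)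
Conditions: LDA (4 equiv), 6, THF, −78 °C; then 5, −78 °C to rt; AcOH quench
Reagents that add atoms: none
Why: Crossed Claisen condensation, in which excess enolate 7 first deprotonates the phenol and then attacks the methyl ester, the product is shielded from further attack as its dianion, and the bulky tert-butyl ester resists self-condensation and lactonisation to the 4-hydroxycoumarin.

Step 4
Reactants: 8 tert-butyl 3-[2-hydroxy-4-(methoxymethoxy)phenyl]-3-oxopropanoate; 3 4-methoxy-3,5-bis(3-methylbut-2-en-1-yl)benzaldehyde
Product: 9 tert-butyl (2E)-2-[2-hydroxy-4-(methoxymethoxy)benzoyl]-3-[4-methoxy-3,5-bis(3-methylbut-2-en-1-yl)phenyl]prop-2-enoate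
Conditions: piperidine (20 mol %), AcOH (20 mol %), 4 Å MS, toluene, rt
Reagents that add atoms: none
Why: Knoevenagel condensation under buffered amine catalysis with water removal, in which the non-enolisable aldehyde 3 can act only as acceptor, the E alkene (aryl trans to the ester, cinnamate-type conjugation) is the expected isomer, and the weakly basic buffer at room temperature should keep the free ortho phenol from adding prematurely.

Step 5
Reactants: 9 tert-butyl (2E)-2-[2-hydroxy-4-(methoxymethoxy)benzoyl]-3-[4-methoxy-3,5-bis(3-methylbut-2-en-1-yl)phenyl]prop-2-enoate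
Product: 11 (2S)-7-hydroxy-2-[4-methoxy-3,5-bis(3-methylbut-2-en-1-yl)phenyl]-2,3-dihydro-4H-chromen-4-one, via tert-butyl flavanone-3-carboxylate 10 (not isolated)
Conditions: N-[3,5-bis(trifluoromethyl)phenyl]thiourea of 9-amino-9-deoxy-epi-quinine or 9-amino-9-deoxy-epi-quinidine (10 mol %, whichever leads to the 2S series), toluene, −25 °C; then TsOH·H2O (2 equiv), 80 °C
Reagents that add atoms: none
Why: The thiourea N–H bonds clamp the ketone and ester carbonyls of 9 while the quinuclidine nitrogen takes the proton of the free ortho phenol of ring A, so that this oxygen (future O1) adds to the benzylic alkene carbon (future C2) inside a chiral hydrogen-bonded ion pair, and protonation at C3 gives 10. This is the known bifunctional cinchona-thiourea intramolecular oxa-Michael addition of alkylidene β-keto esters, followed in the same flask by acid-induced dealkylative decarboxylation. Ring C closes by O1–C2 bond formation in the 6-endo-trig mode. C2 is set by the catalyst, which leaves one face of the bound alkene open (giving 2S, see the assumption), whereas C3 forms as an epimerisable trans centre and is erased together with the ester. The step needs a fast, practically irreversible catalysed addition that outruns the racemic background, and a single nucleophile: the C3 ester lowers the acceptor LUMO, supplies the second binding point and holds the closed form, the low temperature suppresses the uncatalysed path, and O7 is blocked as its MOM ether so that only the ortho phenol can be deprotonated. TsOH·H2O at 80 °C then removes isobutene, CO2 and the MOM acetal without any base, so retro-Michael racemisation is avoided; the ring B methoxy group is twisted out of conjugation by its two ortho prenyl groups and lends little help to C2–O1 ionisation, and no free phenol flanks a prenyl group, so chroman formation is excluded.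

Compound list
1 | 3,5-dibromo-4-methoxybenzaldehyde | COc1c(Br)cc(C=O)cc1Br | starting material
2 | tributyl(3-methylbut-2-en-1-yl)stannane | CCCC[Sn](CCCC)(CCCC)CC=C(C)C | starting material
3 | 4-methoxy-3,5-bis(3-methylbut-2-en-1-yl)benzaldehyde | COc1c(CC=C(C)C)cc(C=O)cc1CC=C(C)C | intermediate
4 | methyl 2,4-dihydroxybenzoate | COC(=O)c1ccc(O)cc1O | starting material
5 | methyl 2-hydroxy-4-(methoxymethoxy)benzoate | COCOc1ccc(C(=O)OC)c(O)c1 | intermediate
6 | tert-butyl acetate | CC(=O)OC(C)(C)C | starting material
7 | lithium enolate of tert-butyl acetate (not isolated) | [Li+].C=C([O-])OC(C)(C)C | intermediate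
8 | tert-butyl 3-[2-hydroxy-4-(methoxymethoxy)phenyl]-3-oxopropanoate | COCOc1ccc(C(=O)CC(=O)OC(C)(C)C)c(O)c1 | intermediate
9 | tert-butyl (2E)-2-[2-hydroxy-4-(methoxymethoxy)benzoyl]-3-[4-methoxy-3,5-bis(3-methylbut-2-en-1-yl)phenyl]prop-2-enoate | COc1c(CC=C(C)C)cc(/C=C(/C(=O)OC(C)(C)C)C(=O)c2ccc(OCOC)cc2O)cc1CC=C(C)C | intermediate
10 | tert-butyl (2S,3R)-7-(methoxymethoxy)-2-[4-methoxy-3,5-bis(3-methylbut-2-en-1-yl)phenyl]-4-oxochromane-3-carboxylate (trans, C3 epimerisable, not isolated) | COc1c(CC=C(C)C)cc([C@@H]2[C@@H](C(=O)OC(C)(C)C)C(=O)c3ccc(OCOC)cc3O2)cc1CC=C(C)C | intermediate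
11 | (2S)-7-hydroxy-2-[4-methoxy-3,5-bis(3-methylbut-2-en-1-yl)phenyl]-2,3-dihydro-4H-chromen-4-one | COc1c(CC=C(C)C)cc([C@@H]2CC(=O)c3ccc(O)cc3O2)cc1CC=C(C)C | target

Total step count: 5. Longest linear sequence: 4 (steps 2, 3, 4 and 5).

Steps most likely to fail

Risk 1 (step 5): facial discrimination in the ring closure may be insufficient. The hot acid stage may also erode the C2 configuration by reversible opening of the O1–C2 bond, or add acid across the prenyl double bonds. The fallback sets out from 3 and comes back at 11, and it replaces catalyst-controlled closure by an acid-free, protecting-group-free closure followed by kinetic resolution.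
- Claisen–Schmidt condensation of 3 with commercial 2,4-dihydroxyacetophenone (KOH, EtOH/H2O, rt) should give (E)-1-(2,4-dihydroxyphenyl)-3-[4-methoxy-3,5-bis(3-methylbut-2-en-1-yl)phenyl]prop-2-en-1-one F1.
- NaOAc in refluxing EtOH closes ring C without stereocontrol to the racemic flavanone F2.
- Asymmetric transfer hydrogenation with RuCl(p-cymene)[(R,R)-TsDPEN] in HCO2H/Et3N at rt forms a 4R carbinol. That sense matches the substrate-preferred cis hydride delivery only in the 2R enantiomer.
- The 2R ketone should therefore be reduced to the cis (2R,4R)-flavan-4-ol F3. The 2S ketone 11 should remain and is separated by chromatography. The isolated alkenes are not touched by this catalyst.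

Risk 2 (step 1): the prenyl group may be transferred through its tertiary terminus, the double bond may migrate into conjugation at 100 °C, or the reaction may stall after the first coupling. The fallback sets out from 1 and comes back at 3.
- Double Stille coupling with allyltributylstannane (Pd(PPh3)4, DMF, 90 °C) has no regiochemical ambiguity and should give 3,5-diallyl-4-methoxybenzaldehyde F4.
- Cross metathesis with 2-methylbut-2-ene (second-generation Grubbs catalyst, CH2Cl2, 40 °C) then converts both allyl groups into prenyl groups and delivers 3.

Risk 3 (step 3): acyl substitution at the ester, which is deactivated by the lithium phenoxide and the para alkoxy group, may be so slow that self-condensation of enolate 7 takes over. The fallback sets out from 5 and comes back at 8, and it exchanges the strongly basic enolate for a neutral magnesium enolate and an activated acyl donor.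
- Saponification (LiOH, THF/H2O, 50 °C, careful acidification to pH 4) should give 2-hydroxy-4-(methoxymethoxy)benzoic acid F5.
- 1,1'-Carbonyldiimidazole in THF converts it into the acyl imidazolide F6.
- Decarboxylative Claisen condensation with potassium mono-tert-butyl malonate, MgCl2 and Et3N (MeCN/THF, rt) furnishes 8.

Further compounds
F1 | step 5 | (E)-1-(2,4-dihydroxyphenyl)-3-[4-methoxy-3,5-bis(3-methylbut-2-en-1-yl)phenyl]prop-2-en-1-one | COc1c(CC=C(C)C)cc(/C=C/C(=O)c2ccc(O)cc2O)cc1CC=C(C)C
F2 | step 5 | racemic 7-hydroxy-2-[4-methoxy-3,5-bis(3-methylbut-2-en-1-yl)phenyl]-2,3-dihydro-4H-chromen-4-one | COc1c(CC=C(C)C)cc(C2CC(=O)c3ccc(O)cc3O2)cc1CC=C(C)C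
F3 | step 5 | (2R,4R)-2-[4-methoxy-3,5-bis(3-methylbut-2-en-1-yl)phenyl]chromane-4,7-diol (cis) | COc1c(CC=C(C)C)cc([C@H]2C[C@@H](O)c3ccc(O)cc3O2)cc1CC=C(C)C
F4 | step 1 | 3,5-diallyl-4-methoxybenzaldehyde | COc1c(CC=C)cc(C=O)cc1CC=C
F5 | step 3 | 2-hydroxy-4-(methoxymethoxy)benzoic acid | COCOc1ccc(C(=O)O)c(O)c1
F6 | step 3 | [2-hydroxy-4-(methoxymethoxy)phenyl](1H-imidazol-1-yl)methanone | COCOc1ccc(C(=O)n2ccnc2)c(O)c1
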